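The earlier runs and the new flask stem from a simulated flask for an exercise.

A one-step world reads its outcome from the charge ratio, but these runs show a ladder: substrate climbs to double product, triple product and tetra adduct, taking 2, 3 and 4 reagent per substrate. The west balance supports this, counting 2.68 reagent per substrate at its last reading against 2.80 charged.

| setting | east | west | south-west | winter | midnight | autumn |
|---|---|---|---|---|---|---|
| substrate | 0.050 M | 0.050 M | 0.050 M | 0.050 M | 0.050 M | 0.050 M |
| reagent | 0.043 M | 0.14 M | 0.31 M | 0.0520 M | 0.130 M | 0.330 M |
| remark | run made earlier | run made earlier | run made earlier |  |  |  |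
| time |  |  |  | 6.0 min | 6.0 min | 6.0 min |

| run | time / min | isomer of the product / % | triple product / % | double product / % | substrate / % | tetra adduct / % |
|---|---|---|---|---|---|---|
| east | 0.667 | 1.4 | 2.8 | 27.3 | 31.3 | 0.1 |
| east | 1.33 | 1.1 | 2.4 | 28.3 | 30.8 | 0 |
| east | 2.00 | 0.2 | 1.9 | 27.6 | 29.0 | 0.3 |
| east | 2.50 | 1.9 | 2.1 | 27.6 | 30.6 | 0 |
| east | 3.00 | 1.4 | 2.3 | 27.3 | 30.7 | 0 |
| west | 0.250 | 2.3 | 26.4 | 51.8 | 6.8 | 0.8 |
| west | 0.417 | 5.5 | 35.2 | 45.0 | 3.6 | 1.0 |
| west | 0.833 | 12.1 | 43.3 | 34.3 | 1.6 | 2.2 |
| west | 1.50 | 18.4 | 46.1 | 24.4 | 2.1 | 4.3 |
| west | 3.00 | 21.7 | 47.7 | 19.0 | 0.7 | 5.5 |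
| south-west | 0.667 | 17.6 | 55.5 | 0.8 | 0 | 23.9 |
| south-west | 1.33 | 19.6 | 37.8 | 0.2 | 0.2 | 41.2 |
| south-west | 2.00 | 16.7 | 29.5 | 0 | 0 | 53.0 |
| south-west | 2.50 | 14.1 | 24.3 | 0.5 | 0.2 | 59.6 |
| south-west | 3.00 | 12.8 | 20.9 | 0.2 | 0 | 65.3 |

(readings scatter by 0.5 percentage points)

- what was read earlier has a scatter of 0.5 percentage points, one standard deviation
- a reading of substrate is of its free form alone

1. which of these there is most of at the end, counted by the substrate in it, winter (tetra adduct / isomer of the product / double product / triple product / substrate)
2. which of these there is most of at the end, counted by the substrate in it, midnight (tetra adduct / isomer of the product / double product / triple product / substrate)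
3. which of these there is most of at the end, counted by the substrate in it, autumn (tetra adduct / isomer of the product / double product / triple product / substrate)
4. how much there is at the end of the one of these that leads, in percent of the substrate charged: winter
5. how much there is at the end of the one of these that leads, in percent of the substrate charged: midnight
6. how much there is at the end of the one of these that leads, in percent of the substrate charged: autumn

The useful quantity is the excess, the reagent charged beyond 3 per substrate, which this reckoning takes as the feed of the last rung. In the south-west run, triple product and its isomer both fall after 1.33 min, so they are counted as one pool, which reads 73.1% at 0.667 min and 33.7% at 3.00 min. Free reagent there averages 0.138 M by balance. The reading is therefore 2.41 /M/min: this is the pool constant, the pseudo-first-order loss rate of the pool per unit of free reagent.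

The excess is −0.0980 M in winter and −0.0200 M in midnight, both negative, so the reckoning expects a lower rung to lead in these flasks. East double product holds near 27.3%, and scaling it by the reagent charge puts winter's double product at 33.0%. Midnight, slightly poorer than west, should lead with triple product a little under the west reading of 47.7%.

Autumn has an excess of 0.180 M. Held constant for 6.0 min, it is reckoned to turn 92.6% of the pool into tetra adduct. The weak link is that constancy, since each tetra adduct consumes reagent. Taking the mean of the start and end excess gives 0.157 M, and so 89.7% tetra adduct.

The forecast says double product at 35% in winter, triple product at 43% in midnight and tetra adduct at 86% in autumn, the last lower than the reckoning here, and holds that “end composition depends on equivalents”.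

The flasks give double product at 34.5% in winter, triple product at 42.5% in midnight and tetra adduct at 89.0% in autumn.

    substrate + reagent → first product + by-product (k = 2.30 /M/s)
    reagent + first product → double product + by-product (k = 5.90 /M/s)
    reagent + double product → triple product + by-product (k = 0.760 /M/s)
    reagent + triple product → tetra adduct + by-product (k = 0.0660 /M/s)
    triple product ⇌ isomer of the product (K = 0.480, k = 0.0130 /s)
    substrate ⇌ dormant form (K = 0.630, k = 0.0190 /s)
    first product → side product (k = 0.00950 /s)

Autumn's pool stands at 10.4% at 6.00 min, and the reforged reckoning left 10.3%. Autumn's tetra adduct stands at 89.0%, against 0.0454% at the reagent charge of winter, and the difference in concentration of reagent is the main reason. The neighbour of midnight charged with 0.030 M substrate has a positive excess of 0.0400 M. The same reckoning gives it 38.3% tetra adduct, and that flask ends at 40.7%.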